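**Plan**
- Retrosynthesis: the O-methyl bond is cut first (hydroxyquinone 16) and the quinone is taken back to a 1,2,4-trioxygenated benzene. The benzene ring is then cut at the two bonds that join the two-carbon unit (the C–OMe carbon and the neighbouring C=O carbon) to the two indolyl-bearing ring carbons.
- This leaves a glycolic acid unit (Weinreb amide 12) and the four-carbon β-diketone 9. Diketone 9 is cut at the prenyl–C bond and at the diketone C–C bond into ketone 3 and acid 5.
- Enabling feature: in the quinone ring, the C=O carbon that lies between the prenyl-bearing carbon and one indolyl-bearing carbon stands 1,3 to the other indolyl-bearing carbon. This four-carbon arc is therefore a masked β-diketone, with a nucleophilic indol-3-ylmethyl CH2 (as dianion) and an electrophilic 3-indolyl ketone, which matches the acyl carbon and α-oxy CH2 of a glycolic acid unit.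
- Forward: the two indole halves are joined as β-diketone 7 and prenylated to 9. The six-membered carbocycle is then closed from 9 and 12 in one flask (Claisen acylation, then aldol aromatisation). Deprotection with air oxidation gives the quinone ring, and O-methylation ends the route.
- Stereochemistry: the target has no stereocentre and no stereogenic double bond. The sp3 centres of 9 and 13 are erased on aromatisation.

Key step: step 6

Remark on the chemistry: β-diketones and triketones are drawn as keto forms although they should exist largely as enols; 10 is taken as a purchased ester.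

**Step 1**
Reactants: 1 3-acetylindole
Product: 3 3-acetyl-1-(phenylsulfonyl)-1H-indole
Conditions: PhSO2Cl (1.2 equiv), NaOH (50% aq), n-Bu4NHSO4 (cat.), CH2Cl2, 0 to 23 °C
Reagents that add atoms: benzenesulfonyl chloride (2), O=S(=O)(Cl)c1ccccc1
Why: Phase-transfer N-sulfonylation of the acidic N–H of a 3-acylindole should be clean, and the sulfonyl group keeps the 3-acyl carbonyl ketone-like for step 6.

**Step 2**
Reactants: 4 indole-3-acetic acid
Product: 5 [1-(phenylsulfonyl)-1H-indol-3-yl]acetic acid
Conditions: NaH (2.2 equiv), THF/DMF, 0 °C; PhSO2Cl (1.05 equiv), 0 to 23 °C; aq. HCl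
Reagents that add atoms: benzenesulfonyl chloride (2), O=S(=O)(Cl)c1ccccc1
Why: N-Sulfonylation of the carboxylate/indolide dianion should occur at the far more nucleophilic nitrogen, and any mixed anhydride is hydrolysed on work-up.

**Step 3**
Reactants: 5 [1-(phenylsulfonyl)-1H-indol-3-yl]acetic acid, 3 3-acetyl-1-(phenylsulfonyl)-1H-indole
Product: 7 1,4-bis[1-(phenylsulfonyl)-1H-indol-3-yl]butane-1,3-dione, via acid chloride 6 (not isolated)
Conditions: 5, (COCl)2, DMF (cat.), CH2Cl2, 0 to 23 °C, evaporate; 3 (2 equiv), LiN(SiMe3)2 (2.1 equiv), toluene/THF, −78 to 0 °C, then crude 6, 0 °C; aq. NH4Cl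
Reagents that add atoms: none
Why: Crossed Claisen-type C-acylation of a preformed lithium ketone enolate by an acid chloride, in which the excess enolate takes up the acidic diketone proton and any ketene formed from 6 would be trapped by the same enolate to the same product.

**Step 4**
Reactants: 7 1,4-bis[1-(phenylsulfonyl)-1H-indol-3-yl]butane-1,3-dione
Product: 9 2-(3-methylbut-2-en-1-yl)-1,4-bis[1-(phenylsulfonyl)-1H-indol-3-yl]butane-1,3-dione (racemic)
Conditions: prenyl bromide (1.05 equiv), K2CO3 (1.5 equiv), acetone, 23 to 40 °C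
Reagents that add atoms: 1-bromo-3-methylbut-2-ene (8), CC(C)=CCBr
Why: C-Alkylation (SN2) of the β-diketone monoanion should take place at the carbon between the two carbonyls, the only site that carbonate ionises.

**Step 5**
Reactants: 10 methyl [(tert-butyldimethylsilyl)oxy]acetate
Product: 12 2-[(tert-butyldimethylsilyl)oxy]-N-methoxy-N-methylacetamide
Conditions: MeNH(OMe)·HCl (1.5 equiv), i-PrMgCl (3.0 equiv), THF, −20 to 0 °C
Reagents that add atoms: N,O-dimethylhydroxylamine hydrochloride (11), CNOC.Cl
Why: Direct ester-to-Weinreb-amide aminolysis by the magnesium amide of N,O-dimethylhydroxylamine should leave the silyl ether untouched.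

**Step 6**
Reactants: 9 2-(3-methylbut-2-en-1-yl)-1,4-bis[1-(phenylsulfonyl)-1H-indol-3-yl]butane-1,3-dione, 12 2-[(tert-butyldimethylsilyl)oxy]-N-methoxy-N-methylacetamide
Product: 14 6-[(tert-butyldimethylsilyl)oxy]-4-(3-methylbut-2-en-1-yl)-2,5-bis[1-(phenylsulfonyl)-1H-indol-3-yl]benzene-1,3-diol, via triketone 13 (not isolated)
Conditions: LiN(i-Pr)2 (2.05 equiv), THF, −78 to 0 °C; 12 (1.2 equiv), −78 to 0 °C; AcOH (2.2 equiv), then DBU (3 equiv), 0 to 50 °C, same flask
Reagents that add atoms: none
Why: Two equivalents of base should convert 9 into its dianion (central CH first, then the only other α-position, the indol-3-ylmethyl CH2), and this terminal carbanion is acylated by 12, which makes the first ring bond, from the future C–OMe carbon to an indolyl-bearing carbon; protonation frees triketone 13, whose silyloxymethyl ketone enolises under DBU and adds to the 3-indolyl ketone, and loss of water followed by two enolisations makes the second ring bond, from the future C=O carbon to the other indolyl-bearing carbon, inside a benzene ring. The closest known reaction type is the polyketide-type resorcinol synthesis, in which a β-diketone dianion is acylated at its terminal carbon and the resulting 1,3,5-triketone aromatises by intramolecular aldol condensation. The carbocycle closes in the 6-(enolendo)-exo-trig mode. No stereocentre has to be controlled, because the two sp3 centres of 13 disappear on aromatisation. The step needs C-acylation at the terminal carbon only, which the dianion secures (its last-formed carbanion is the most reactive site, and the chelated Weinreb adduct cannot react twice or be enolised by the dianion). It also needs carbocyclisation in place of O-cyclisation to a 4-pyranone, which the basic acid-free medium and the N-sulfonyl group (it keeps the 3-acylindole carbonyl from behaving as a vinylogous amide) should secure.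

**Step 7**
Reactants: 14 6-[(tert-butyldimethylsilyl)oxy]-4-(3-methylbut-2-en-1-yl)-2,5-bis[1-(phenylsulfonyl)-1H-indol-3-yl]benzene-1,3-diol
Product: 16 2-hydroxy-3,6-di(1H-indol-3-yl)-5-(3-methylbut-2-en-1-yl)-1,4-benzoquinone, via benzenetriol 15 (not isolated)
Conditions: NaOH (2 M aq, excess), MeOH/THF, 60 °C, argon; then O2 (air), 23 °C; 1 M HCl
Reagents that add atoms: none
Why: Hydroxide should cleave both N-sulfonyl groups at sulfur and the aryl silyl ether at silicon, and the freed 1,2,4-trihydroxybenzene autoxidises as its phenolate to the 2-hydroxy-1,4-benzoquinone, the single para pair of oxygens fixing the quinone carbonyls.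

**Step 8**
Reactants: 16 2-hydroxy-3,6-di(1H-indol-3-yl)-5-(3-methylbut-2-en-1-yl)-1,4-benzoquinone
Product: 18 2-methoxy-3,6-di(1H-indol-3-yl)-5-(3-methylbut-2-en-1-yl)-1,4-benzoquinone
Conditions: MeI (1.5 equiv), K2CO3 (1.2 equiv), acetone, 23 °C
Reagents that add atoms: iodomethane (17), CI
Why: The hydroxyquinone is a vinylogous carboxylic acid, far more acidic than the indole N–H, so carbonate ionises only it and SN2 O-methylation at the less hindered oxygen should give the para-quinone methyl ether.

**Compound list**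
1 | 3-acetylindole | CC(=O)c1c[nH]c2ccccc12 | starting material
2 | benzenesulfonyl chloride | O=S(=O)(Cl)c1ccccc1 | starting material
3 | 3-acetyl-1-(phenylsulfonyl)-1H-indole | CC(=O)c1cn(S(=O)(=O)c2ccccc2)c2ccccc12 | intermediate
4 | indole-3-acetic acid | OC(=O)Cc1c[nH]c2ccccc12 | starting material
5 | [1-(phenylsulfonyl)-1H-indol-3-yl]acetic acid | OC(=O)Cc1cn(S(=O)(=O)c2ccccc2)c2ccccc12 | intermediate
6 | [1-(phenylsulfonyl)-1H-indol-3-yl]acetyl chloride (not isolated) | ClC(=O)Cc1cn(S(=O)(=O)c2ccccc2)c2ccccc12 | intermediate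
7 | 1,4-bis[1-(phenylsulfonyl)-1H-indol-3-yl]butane-1,3-dione | O=C(CC(=O)Cc1cn(S(=O)(=O)c2ccccc2)c2ccccc12)c1cn(S(=O)(=O)c2ccccc2)c2ccccc12 | intermediate
8 | 1-bromo-3-methylbut-2-ene (prenyl bromide) | CC(C)=CCBr | starting material
9 | 2-(3-methylbut-2-en-1-yl)-1,4-bis[1-(phenylsulfonyl)-1H-indol-3-yl]butane-1,3-dione (racemic) | CC(C)=CCC(C(=O)Cc1cn(S(=O)(=O)c2ccccc2)c2ccccc12)C(=O)c1cn(S(=O)(=O)c2ccccc2)c2ccccc12 | intermediate
10 | methyl [(tert-butyldimethylsilyl)oxy]acetate | COC(=O)CO[Si](C)(C)C(C)(C)C | starting material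
11 | N,O-dimethylhydroxylamine hydrochloride | CNOC.Cl | starting material
12 | 2-[(tert-butyldimethylsilyl)oxy]-N-methoxy-N-methylacetamide | CON(C)C(=O)CO[Si](C)(C)C(C)(C)C | intermediate
13 | 1-[(tert-butyldimethylsilyl)oxy]-5-(3-methylbut-2-en-1-yl)-3,6-bis[1-(phenylsulfonyl)-1H-indol-3-yl]hexane-2,4,6-trione (mixture of diastereomers, not isolated) | CC(C)=CCC(C(=O)c1cn(S(=O)(=O)c2ccccc2)c2ccccc12)C(=O)C(C(=O)CO[Si](C)(C)C(C)(C)C)c1cn(S(=O)(=O)c2ccccc2)c2ccccc12 | intermediate
14 | 6-[(tert-butyldimethylsilyl)oxy]-4-(3-methylbut-2-en-1-yl)-2,5-bis[1-(phenylsulfonyl)-1H-indol-3-yl]benzene-1,3-diol | CC(C)=CCc1c(O)c(-c2cn(S(=O)(=O)c3ccccc3)c3ccccc23)c(O)c(O[Si](C)(C)C(C)(C)C)c1-c1cn(S(=O)(=O)c2ccccc2)c2ccccc12 | intermediate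
15 | 3,6-di(1H-indol-3-yl)-5-(3-methylbut-2-en-1-yl)benzene-1,2,4-triol (not isolated) | CC(C)=CCc1c(O)c(-c2c[nH]c3ccccc23)c(O)c(O)c1-c1c[nH]c2ccccc12 | intermediate
16 | 2-hydroxy-3,6-di(1H-indol-3-yl)-5-(3-methylbut-2-en-1-yl)-1,4-benzoquinone | CC(C)=CCC1=C(c2c[nH]c3ccccc23)C(=O)C(O)=C(c2c[nH]c3ccccc23)C1=O | intermediate
17 | iodomethane | CI | starting material
18 | 2-methoxy-3,6-di(1H-indol-3-yl)-5-(3-methylbut-2-en-1-yl)-1,4-benzoquinone | COC1=C(c2c[nH]c3ccccc23)C(=O)C(CC=C(C)C)=C(c2c[nH]c3ccccc23)C1=O | target

Total step count: 8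
Longest linear sequence: 6 steps (steps 2, 3, 4, 6, 7, 8; steps 1 and 5 feed in)

**Steps most likely to fail**

Step 6. After the Claisen acylation, the hindered and weakly acidic silyloxy-methylene may fail to add to the aryl ketone, so that the triketone drains into O-cyclisation to a 4-pyranone or into retro-Claisen cleavage. The fallback sets out from 9 and replaces the oxygenated two-carbon unit by a plain acetyl unit, putting the missing ring oxygen in afterwards. The dianion of 9 (LiN(i-Pr)2, 2.05 equiv) would be acylated with N-methoxy-N-methylacetamide to 2-(3-methylbut-2-en-1-yl)-1,4-bis[1-(phenylsulfonyl)-1H-indol-3-yl]hexane-1,3,5-trione F1. Its unhindered methyl group should close the ring under DBU (orcinol-type aldol aromatisation) to 4-(3-methylbut-2-en-1-yl)-2,5-bis[1-(phenylsulfonyl)-1H-indol-3-yl]benzene-1,3-diol F2. Teuber oxidation with (KSO3)2NO in KH2PO4-buffered acetone/water at the free position para to a hydroxyl should give 2-hydroxy-5-(3-methylbut-2-en-1-yl)-3,6-bis[1-(phenylsulfonyl)-1H-indol-3-yl]-1,4-benzoquinone F3. NaOH in MeOH/THF at 60 °C would then remove both sulfonyl groups, and the route is rejoined at 16.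

Step 7. Hydroxide attack at the hindered N-sulfonyl groups may be slow, while the electron-rich polyphenolate decomposes oxidatively in warm base. The fallback sets out from 14 and separates the two unmaskings under non-nucleophilic conditions. Electron-transfer cleavage of the N–S bonds with sodium naphthalenide (NaC10H8) in THF at −78 °C should give 6-[(tert-butyldimethylsilyl)oxy]-2,5-di(1H-indol-3-yl)-4-(3-methylbut-2-en-1-yl)benzene-1,3-diol F4. n-Bu4NF in THF at 0 °C, followed by exposure to air, would then remove the silyl group and oxidise the triol, and the route is rejoined at 16.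

Step 3. Proton loss from the acidic arylacetyl chloride (ketene dimerisation) and O-acylation of the enolate may erode C-acylation. The fallback sets out from 5 and makes the same C–C bond by aldol addition at the alcohol oxidation level. BH3·THF would reduce 5 to 2-[1-(phenylsulfonyl)-1H-indol-3-yl]ethanol F5, and Dess–Martin periodinane would give [1-(phenylsulfonyl)-1H-indol-3-yl]acetaldehyde F6. Addition of the lithium enolate of 3 (LiN(SiMe3)2, THF, −78 °C) should give 3-hydroxy-1,4-bis[1-(phenylsulfonyl)-1H-indol-3-yl]butan-1-one F7 (racemic). A second Dess–Martin oxidation would then give the β-diketone, and the route is rejoined at 7.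

**Further compounds**
F1 | step 6 | 2-(3-methylbut-2-en-1-yl)-1,4-bis[1-(phenylsulfonyl)-1H-indol-3-yl]hexane-1,3,5-trione | CC(=O)C(c1cn(S(=O)(=O)c2ccccc2)c2ccccc12)C(=O)C(CC=C(C)C)C(=O)c1cn(S(=O)(=O)c2ccccc2)c2ccccc12
F2 | step 6 | 4-(3-methylbut-2-en-1-yl)-2,5-bis[1-(phenylsulfonyl)-1H-indol-3-yl]benzene-1,3-diol | CC(C)=CCc1c(O)c(-c2cn(S(=O)(=O)c3ccccc3)c3ccccc23)c(O)cc1-c1cn(S(=O)(=O)c2ccccc2)c2ccccc12
F3 | step 6 | 2-hydroxy-5-(3-methylbut-2-en-1-yl)-3,6-bis[1-(phenylsulfonyl)-1H-indol-3-yl]-1,4-benzoquinone | CC(C)=CCC1=C(c2cn(S(=O)(=O)c3ccccc3)c3ccccc23)C(=O)C(O)=C(c2cn(S(=O)(=O)c3ccccc3)c3ccccc23)C1=O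
F4 | step 7 | 6-[(tert-butyldimethylsilyl)oxy]-2,5-di(1H-indol-3-yl)-4-(3-methylbut-2-en-1-yl)benzene-1,3-diol | CC(C)=CCc1c(O)c(-c2c[nH]c3ccccc23)c(O)c(O[Si](C)(C)C(C)(C)C)c1-c1c[nH]c2ccccc12
F5 | step 3 | 2-[1-(phenylsulfonyl)-1H-indol-3-yl]ethanol | OCCc1cn(S(=O)(=O)c2ccccc2)c2ccccc12
F6 | step 3 | [1-(phenylsulfonyl)-1H-indol-3-yl]acetaldehyde | O=CCc1cn(S(=O)(=O)c2ccccc2)c2ccccc12
F7 | step 3 | 3-hydroxy-1,4-bis[1-(phenylsulfonyl)-1H-indol-3-yl]butan-1-one (racemic) | O=C(CC(O)Cc1cn(S(=O)(=O)c2ccccc2)c2ccccc12)c1cn(S(=O)(=O)c2ccccc2)c2ccccc12
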